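Assumption: atom labels C-1 to C-15 follow germacrane numbering (C-6 lactone carbinol, C-8 ester carbinol, C-14 formyl, C-15 hydroxymethyl); the target SMILES is read as 6R,7S,8R with a cis-fused lactone, O-8 trans to the C-7 side chain, and both ring olefins cis within the ring.

**Retrosynthetic overview**
1. 21 ⇐ enol triflate 20 (Pd-catalysed formylation, C-14 from CO) ⇐ 19 (allylic hydroxylation at C-15) ⇐ 18 (acylation of O-8).
2. cis-Lactone 18 ⇐ ten-membered dienone triflate 15 (1,2-reduction at C-6, then O-6 closes onto the C-12 ester).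
3. 15 ⇐ bicyclic ketol 13 by retro-aldol four-carbon ring expansion (C-1–C-6 cleavage, enolate trapped as triflate).
4. 13 ⇐ β-diketone 12 by intramolecular allylindium addition (C-6–C-7 bond, sets C-7) ⇐ enone 9 + aldehyde 8 (aldol, oxidation).
5. 8 ⇐ aldehyde 4 + acrylate 5 (Baylis–Hillman, SN2′ bromination, ozonolysis) ⇐ ethyl glyoxylate 1 (asymmetric allylation sets C-8). Ring order: ring A (bought) → ring B (decalin) → ten-membered carbocycle → γ-lactone.

**Route**

Step 1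
Reactants: 1 ethyl glyoxylate
Product: 2 ethyl (2R)-2-hydroxypent-4-enoate
Conditions: allylboronic acid pinacol ester, (R)-TRIP (5 mol %), toluene, −30 °C; aqueous work-up
Reagents that add atoms: allylboronic acid pinacol ester, C=CCB1OC(C)(C)C(C)(C)O1
Why: Chiral phosphoric acid-catalysed asymmetric allylboration through a closed chair transition state delivers the allyl group to the Re face of the aldehyde and sets C-8 as R.

Step 2
Reactants: 2 ethyl (2R)-2-hydroxypent-4-enoate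
Product: 3 ethyl (2R)-2-[(tert-butyldimethylsilyl)oxy]pent-4-enoate
Conditions: TBSCl, imidazole, DMF, 25 °C
Reagents that add atoms: tert-butyldimethylsilyl chloride, CC(C)(C)[Si](C)(C)Cl
Why: Imidazole-promoted silylation protects O-8 as an ether that survives up to step 12 and, unlike an ester, cannot be expelled by the later allylindium; C-8 is untouched.

Step 3
Reactants: 3 ethyl (2R)-2-[(tert-butyldimethylsilyl)oxy]pent-4-enoate
Product: 4 (2R)-2-[(tert-butyldimethylsilyl)oxy]pent-4-enal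
Conditions: DIBAL-H, CH2Cl2, −78 °C; Rochelle salt
Reagents that add atoms: none
Why: Low-temperature DIBAL-H half-reduction of an α-silyloxy ester stops at the aluminium hemiacetal and releases the aldehyde on work-up without epimerising C-8.

Step 4
Reactants: 4 (2R)-2-[(tert-butyldimethylsilyl)oxy]pent-4-enal; 5 tert-butyl acrylate
Product: 6 tert-butyl (3RS,4R)-4-[(tert-butyldimethylsilyl)oxy]-3-hydroxy-2-methylidenehept-6-enoate
Conditions: DABCO (1 equiv), neat 5 (5 equiv), 25 °C, 5 d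
Reagents that add atoms: none
Why: Morita–Baylis–Hillman reaction joins the acrylate α-carbon (C-11) to the activated α-alkoxy aldehyde carbon (C-7); the new carbinol centre is a mixture that is erased in step 5.

Step 5
Reactants: 6 tert-butyl (3RS,4R)-4-[(tert-butyldimethylsilyl)oxy]-3-hydroxy-2-methylidenehept-6-enoate
Product: 7 tert-butyl (2Z,4R)-2-(bromomethyl)-4-[(tert-butyldimethylsilyl)oxy]hepta-2,6-dienoate
Conditions: NBS, Me2S, CH2Cl2, 0 → 25 °C
Reagents that add atoms: N-bromosuccinimide, BrN1C(=O)CCC1=O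
Why: Corey–Kim-type activation of the allylic alcohol and SN2′ attack of bromide gives the (Z)-2-(bromomethyl)enoate, as is general for Baylis–Hillman adducts, and C-7 becomes sp2.

Step 6
Reactants: 7 tert-butyl (2Z,4R)-2-(bromomethyl)-4-[(tert-butyldimethylsilyl)oxy]hepta-2,6-dienoate
Product: 8 tert-butyl (2Z,4R)-2-(bromomethyl)-4-[(tert-butyldimethylsilyl)oxy]-6-oxohex-2-enoate
Conditions: O3, acetone/H2O (19:1), 0 °C
Reagents that add atoms: ozone, [O-][O+]=O
Why: Ozonolysis cleaves the terminal olefin far faster than the ester-conjugated one, and water traps the carbonyl oxide so the aldehyde forms without a reductant that would attack the allylic bromide.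

Step 7
Reactants: 9 3-methylcyclohex-2-en-1-one; 8 tert-butyl (2Z,4R)-2-(bromomethyl)-4-[(tert-butyldimethylsilyl)oxy]-6-oxohex-2-enoate
Product: 11 tert-butyl (2Z,4R)-2-(bromomethyl)-4-[(tert-butyldimethylsilyl)oxy]-6-hydroxy-6-(4-methyl-2-oxocyclohex-3-en-1-yl)hex-2-enoate, via lithium dienolate 10 (not isolated)
Conditions: LDA, THF, −78 °C; then 8, −78 °C, 10 min; AcOH
Reagents that add atoms: none
Why: Kinetic α′-deprotonation gives the cross-conjugated dienolate, whose aldol addition at −78 °C outruns alkylation by the allylic bromide; the new centres C-1 and C-10 form as mixtures and both become sp2 later.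

Step 8
Reactants: 11 tert-butyl (2Z,4R)-2-(bromomethyl)-4-[(tert-butyldimethylsilyl)oxy]-6-hydroxy-6-(4-methyl-2-oxocyclohex-3-en-1-yl)hex-2-enoate
Product: 12 tert-butyl (2Z,4R)-2-(bromomethyl)-4-[(tert-butyldimethylsilyl)oxy]-6-(4-methyl-2-oxocyclohex-3-en-1-yl)-6-oxohex-2-enoate
Conditions: Dess–Martin periodinane, CH2Cl2, 0 °C
Reagents that add atoms: none
Why: Dess–Martin oxidation of the β-hydroxy ketone gives the largely enolised β-diketone, removes the C-10 and C-1 stereocentres and leaves the allylic bromide alone.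

Step 9
Reactants: 12 tert-butyl (2Z,4R)-2-(bromomethyl)-4-[(tert-butyldimethylsilyl)oxy]-6-(4-methyl-2-oxocyclohex-3-en-1-yl)-6-oxohex-2-enoate
Product: 13 tert-butyl 2-[(1S,2R)-2-[(tert-butyldimethylsilyl)oxy]-8a-hydroxy-7-methyl-4-oxo-1,2,3,4,4a,5,6,8a-octahydronaphthalen-1-yl]prop-2-enoate
Conditions: indium powder, THF/H2O (3:1), 25 °C, 0.01 M
Reagents that add atoms: none
Why: Barbier-type 2-(alkoxycarbonyl)allylation in which the allylindium at C-13 adds through its γ-carbon (C-7) to ring ketone C-6, the only carbonyl reachable through a six-membered chair, while A(1,3) strain of the (Z)-olefin and an equatorial silyloxy group place the new C-7–C-11 bond trans to O-8 (7S); the ring-fusion centres are lost in step 10.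

Step 10
Reactants: 13 tert-butyl 2-[(1S,2R)-2-[(tert-butyldimethylsilyl)oxy]-8a-hydroxy-7-methyl-4-oxo-1,2,3,4,4a,5,6,8a-octahydronaphthalen-1-yl]prop-2-enoate
Product: 15 (1E,5Z,8S,9R)-8-[3-(tert-butoxy)-3-oxoprop-1-en-2-yl]-9-[(tert-butyldimethylsilyl)oxy]-5-methyl-7-oxocyclodeca-1,5-dien-1-yl trifluoromethanesulfonate, via potassium enolate 14 (not isolated)
Conditions: PhNTf2 (1.2 equiv) present from the start, KHMDS (1.05 equiv), 18-crown-6, THF, −78 → 0 °C; aq NH4Cl
Reagents that add atoms: N-phenylbis(trifluoromethanesulfonimide), O=S(=O)(N(c1ccccc1)S(=O)(=O)C(F)(F)F)C(F)(F)F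
Why: Proposed new method: deprotonating the tertiary alcohol triggers retro-aldol cleavage of the ring-fusion bond C-1–C-6 (the alkoxide lone pair, the breaking σ bond and the C-10 carbonyl π* are aligned in the cis-fused ketol, and the tert-butyl ester resists the alkoxide), the cis-fused aldolate with its axial C-1–C-2 bond opens to the ten-membered (E)-enolate with a ring-cis C-1=C-10 bond, which is also the only unstrained one, and the triflimide already present traps it before it can re-close or transfer a proton from C-7; the closest known reactions are the retro-aldol ring expansion of the De Mayo sequence and O-triflation of kinetic ketone enolates.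

Step 11
Reactants: 15 (1E,5Z,8S,9R)-8-[3-(tert-butoxy)-3-oxoprop-1-en-2-yl]-9-[(tert-butyldimethylsilyl)oxy]-5-methyl-7-oxocyclodeca-1,5-dien-1-yl trifluoromethanesulfonate
Product: 16 (1E,5Z,7R,8R,9R)-8-[3-(tert-butoxy)-3-oxoprop-1-en-2-yl]-9-[(tert-butyldimethylsilyl)oxy]-7-hydroxy-5-methylcyclodeca-1,5-dien-1-yl trifluoromethanesulfonate
Conditions: NaBH4, CeCl3·7H2O, MeOH, −78 °C
Reagents that add atoms: none
Why: Luche 1,2-reduction of the enone in which Felkin–Anh attack from the ring periphery (anti to the C-7–C-8 bond) and 1,3-anti induction from the C-8 silyloxy group reinforce each other and give the 6R alcohol with O-6 cis to the acrylate.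

Step 12
Reactants: 16 (1E,5Z,7R,8R,9R)-8-[3-(tert-butoxy)-3-oxoprop-1-en-2-yl]-9-[(tert-butyldimethylsilyl)oxy]-7-hydroxy-5-methylcyclodeca-1,5-dien-1-yl trifluoromethanesulfonate
Product: 18 (3aS,4R,6E,10Z,11aR)-4-hydroxy-10-methyl-3-methylidene-2-oxo-2,3,3a,4,5,8,9,11a-octahydrocyclodeca[b]furan-6-yl trifluoromethanesulfonate, via silyl lactone 17 (not isolated)
Conditions: KOtBu (0.2 equiv), THF, 0 °C; then HF·pyridine, 0 → 25 °C
Reagents that add atoms: none
Why: Alkoxide-catalysed 5-exo-trig transesterification turns the syn γ-hydroxy tert-butyl ester into the cis-fused α-methylene-γ-lactone with retention at C-6 while O-8 is still silylated, and buffered fluoride then frees O-8 without touching the enol triflate.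

Step 13
Reactants: 18 (3aS,4R,6E,10Z,11aR)-4-hydroxy-10-methyl-3-methylidene-2-oxo-2,3,3a,4,5,8,9,11a-octahydrocyclodeca[b]furan-6-yl trifluoromethanesulfonate
Product: 19 (3aS,4R,6E,10Z,11aR)-10-methyl-3-methylidene-2-oxo-6-{[(trifluoromethyl)sulfonyl]oxy}-2,3,3a,4,5,8,9,11a-octahydrocyclodeca[b]furan-4-yl 3-methylbutanoate
Conditions: 3-methylbutanoyl chloride, pyridine, DMAP (cat.), CH2Cl2, 0 °C
Reagents that add atoms: 3-methylbutanoyl chloride, CC(C)CC(=O)Cl
Why: DMAP-catalysed acylation of the only free hydroxyl installs the isovalerate at O-8 with retention.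

Step 14
Reactants: 19 (3aS,4R,6E,10Z,11aR)-10-methyl-3-methylidene-2-oxo-6-{[(trifluoromethyl)sulfonyl]oxy}-2,3,3a,4,5,8,9,11a-octahydrocyclodeca[b]furan-4-yl 3-methylbutanoate
Product: 20 (3aS,4R,6E,10E,11aR)-10-(hydroxymethyl)-3-methylidene-2-oxo-6-{[(trifluoromethyl)sulfonyl]oxy}-2,3,3a,4,5,8,9,11a-octahydrocyclodeca[b]furan-4-yl 3-methylbutanoate
Conditions: SeO2 (0.5 equiv), tBuOOH (3 equiv), CH2Cl2, 25 °C
Reagents that add atoms: selenium dioxide, O=[Se]=O (oxygen carrier); tert-butyl hydroperoxide, CC(C)(C)OO (terminal oxygen source)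
Why: Riley-type allylic hydroxylation (ene reaction, then [2,3]-shift of the allylseleninic acid) attacks the only electron-rich olefin C-4=C-5 at its (E)-methyl group, the enol triflate and acrylate olefins being deactivated, and returns the double bond with its ring-cis geometry.

Step 15
Reactants: 20 (3aS,4R,6E,10E,11aR)-10-(hydroxymethyl)-3-methylidene-2-oxo-6-{[(trifluoromethyl)sulfonyl]oxy}-2,3,3a,4,5,8,9,11a-octahydrocyclodeca[b]furan-4-yl 3-methylbutanoate
Product: 21 (3aS,4R,6E,10E,11aR)-6-formyl-10-(hydroxymethyl)-3-methylidene-2-oxo-2,3,3a,4,5,8,9,11a-octahydrocyclodeca[b]furan-4-yl 3-methylbutanoate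
Conditions: Pd(PPh3)4 (5 mol %), CO (1 atm), Bu3SnH (slow addition), LiCl, THF, 50 °C
Reagents that add atoms: carbon monoxide, [C-]#[O+]
Why: Stille-type reductive carbonylation in which zerovalent palladium inserts into the vinyl triflate, CO inserts and tin hydride delivers hydride, giving the enal with retention of the C-1=C-10 geometry so that the formyl group lies trans to C-2.

**Compound list**
1 | ethyl glyoxylate | O=CC(=O)OCC | starting material
2 | ethyl (2R)-2-hydroxypent-4-enoate | C=CC[C@@H](O)C(=O)OCC | intermediate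
3 | ethyl (2R)-2-[(tert-butyldimethylsilyl)oxy]pent-4-enoate | C=CC[C@@H](O[Si](C)(C)C(C)(C)C)C(=O)OCC | intermediate
4 | (2R)-2-[(tert-butyldimethylsilyl)oxy]pent-4-enal | C=CC[C@@H](O[Si](C)(C)C(C)(C)C)C=O | intermediate
5 | tert-butyl acrylate | C=CC(=O)OC(C)(C)C | starting material
6 | tert-butyl (3RS,4R)-4-[(tert-butyldimethylsilyl)oxy]-3-hydroxy-2-methylidenehept-6-enoate (C-3 epimers) | C=CC[C@@H](O[Si](C)(C)C(C)(C)C)C(O)C(=C)C(=O)OC(C)(C)C | intermediate
7 | tert-butyl (2Z,4R)-2-(bromomethyl)-4-[(tert-butyldimethylsilyl)oxy]hepta-2,6-dienoate | C=CC[C@@H](O[Si](C)(C)C(C)(C)C)/C=C(\CBr)C(=O)OC(C)(C)C | intermediate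
8 | tert-butyl (2Z,4R)-2-(bromomethyl)-4-[(tert-butyldimethylsilyl)oxy]-6-oxohex-2-enoate | O=CC[C@@H](O[Si](C)(C)C(C)(C)C)/C=C(\CBr)C(=O)OC(C)(C)C | intermediate
9 | 3-methylcyclohex-2-en-1-one | CC1=CC(=O)CCC1 | starting material
10 | lithium 5-methylcyclohexa-1,5-dien-1-olate | [Li+].[O-]C1=CCCC(C)=C1 | intermediate
11 | tert-butyl (2Z,4R)-2-(bromomethyl)-4-[(tert-butyldimethylsilyl)oxy]-6-hydroxy-6-(4-methyl-2-oxocyclohex-3-en-1-yl)hex-2-enoate (mixture at C-6 and ring C-1) | CC1=CC(=O)C(CC1)C(O)C[C@@H](O[Si](C)(C)C(C)(C)C)/C=C(\CBr)C(=O)OC(C)(C)C | intermediate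
12 | tert-butyl (2Z,4R)-2-(bromomethyl)-4-[(tert-butyldimethylsilyl)oxy]-6-(4-methyl-2-oxocyclohex-3-en-1-yl)-6-oxohex-2-enoate (enolised β-diketone) | CC1=CC(=O)C(CC1)C(=O)C[C@@H](O[Si](C)(C)C(C)(C)C)/C=C(\CBr)C(=O)OC(C)(C)C | intermediate
13 | tert-butyl 2-[(1S,2R)-2-[(tert-butyldimethylsilyl)oxy]-8a-hydroxy-7-methyl-4-oxo-1,2,3,4,4a,5,6,8a-octahydronaphthalen-1-yl]prop-2-enoate (cis-fused ketol expected; C-4a and C-8a not controlled, both lost in step 10) | CC1=CC2(O)C(CC1)C(=O)C[C@@H](O[Si](C)(C)C(C)(C)C)[C@@H]2C(=C)C(=O)OC(C)(C)C | intermediate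
14 | potassium (1E,5Z,8S,9R)-8-[3-(tert-butoxy)-3-oxoprop-1-en-2-yl]-9-[(tert-butyldimethylsilyl)oxy]-5-methyl-7-oxocyclodeca-1,5-dien-1-olate | [K+].C/C1=C/C(=O)[C@@H](C(=C)C(=O)OC(C)(C)C)[C@H](O[Si](C)(C)C(C)(C)C)C/C([O-])=C\CC1 | intermediate
15 | (1E,5Z,8S,9R)-8-[3-(tert-butoxy)-3-oxoprop-1-en-2-yl]-9-[(tert-butyldimethylsilyl)oxy]-5-methyl-7-oxocyclodeca-1,5-dien-1-yl trifluoromethanesulfonate | C/C1=C/C(=O)[C@@H](C(=C)C(=O)OC(C)(C)C)[C@H](O[Si](C)(C)C(C)(C)C)C/C(OS(=O)(=O)C(F)(F)F)=C\CC1 | intermediate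
16 | (1E,5Z,7R,8R,9R)-8-[3-(tert-butoxy)-3-oxoprop-1-en-2-yl]-9-[(tert-butyldimethylsilyl)oxy]-7-hydroxy-5-methylcyclodeca-1,5-dien-1-yl trifluoromethanesulfonate | C/C1=C/[C@@H](O)[C@@H](C(=C)C(=O)OC(C)(C)C)[C@H](O[Si](C)(C)C(C)(C)C)C/C(OS(=O)(=O)C(F)(F)F)=C\CC1 | intermediate
17 | (3aR,4R,6E,10Z,11aR)-4-[(tert-butyldimethylsilyl)oxy]-10-methyl-3-methylidene-2-oxo-2,3,3a,4,5,8,9,11a-octahydrocyclodeca[b]furan-6-yl trifluoromethanesulfonate | C=C1C(=O)O[C@@H]2/C=C(/C)CC/C=C(/OS(=O)(=O)C(F)(F)F)C[C@@H](O[Si](C)(C)C(C)(C)C)[C@H]12 | intermediate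
18 | (3aS,4R,6E,10Z,11aR)-4-hydroxy-10-methyl-3-methylidene-2-oxo-2,3,3a,4,5,8,9,11a-octahydrocyclodeca[b]furan-6-yl trifluoromethanesulfonate | C=C1C(=O)O[C@@H]2/C=C(/C)CC/C=C(/OS(=O)(=O)C(F)(F)F)C[C@@H](O)[C@H]12 | intermediate
19 | (3aS,4R,6E,10Z,11aR)-10-methyl-3-methylidene-2-oxo-6-{[(trifluoromethyl)sulfonyl]oxy}-2,3,3a,4,5,8,9,11a-octahydrocyclodeca[b]furan-4-yl 3-methylbutanoate | C=C1C(=O)O[C@@H]2/C=C(/C)CC/C=C(/OS(=O)(=O)C(F)(F)F)C[C@@H](OC(=O)CC(C)C)[C@H]12 | intermediate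
20 | (3aS,4R,6E,10E,11aR)-10-(hydroxymethyl)-3-methylidene-2-oxo-6-{[(trifluoromethyl)sulfonyl]oxy}-2,3,3a,4,5,8,9,11a-octahydrocyclodeca[b]furan-4-yl 3-methylbutanoate | C=C1C(=O)O[C@@H]2/C=C(/CO)CC/C=C(/OS(=O)(=O)C(F)(F)F)C[C@@H](OC(=O)CC(C)C)[C@H]12 | intermediate
21 | (3aS,4R,6E,10E,11aR)-6-formyl-10-(hydroxymethyl)-3-methylidene-2-oxo-2,3,3a,4,5,8,9,11a-octahydrocyclodeca[b]furan-4-yl 3-methylbutanoate | C=C1C(=O)O[C@@H]2/C=C(/CO)CC/C=C(/C=O)C[C@@H](OC(=O)CC(C)C)[C@H]12 | target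

**Step count and risks**
Total: 15 steps. Longest linear sequence: 15 steps (1 → 21); 5 and 9 are bought and enter in steps 4 and 7.

The three steps most likely to fail:

Step 10 (the proposed ring expansion). The aldolate may re-close, attack the ester, or lose the C-1=C-10 geometry. The fallback uses the known epoxy-alcohol Grob fragmentation; it sets out from 13 and comes back at 21. The C-10 ketone of 13 is methylenated with dimethylsulfonium methylide (Me3SI, KHMDS, THF, −10 °C, attack on the convex face) to the spiro-epoxide tert-butyl 2-[(3'R,4'S)-3'-[(tert-butyldimethylsilyl)oxy]-4a'-hydroxy-6'-methyl-3',4',4a',7',8',8a'-hexahydro-2'H-spiro[oxirane-2,1'-naphthalen]-4'-yl]prop-2-enoate F1. Ti(OiPr)4 in CH2Cl2 at 40 °C fragments it to the ten-membered dienone tert-butyl 2-[(1S,3Z,7E,10R)-10-[(tert-butyldimethylsilyl)oxy]-8-(hydroxymethyl)-4-methyl-2-oxocyclodeca-3,7-dien-1-yl]prop-2-enoate F2, which already carries C-14 as a hydroxymethyl group. Luche reduction gives tert-butyl 2-[(1R,2R,3Z,7E,10R)-10-[(tert-butyldimethylsilyl)oxy]-2-hydroxy-8-(hydroxymethyl)-4-methylcyclodeca-3,7-dien-1-yl]prop-2-enoate F3. Lactonisation and desilylation under the conditions of step 12 give (3aS,4R,6E,10Z,11aR)-4-hydroxy-6-(hydroxymethyl)-10-methyl-3-methylidene-3a,4,5,8,9,11a-hexahydrocyclodeca[b]furan-2(3H)-one F4. MnO2 oxidises only the allylic primary alcohol to (3aS,4R,6E,10Z,11aR)-4-hydroxy-10-methyl-3-methylidene-2-oxo-2,3,3a,4,5,8,9,11a-octahydrocyclodeca[b]furan-6-carbaldehyde F5. Acylation as in step 13 gives (3aS,4R,6E,10Z,11aR)-6-formyl-10-methyl-3-methylidene-2-oxo-2,3,3a,4,5,8,9,11a-octahydrocyclodeca[b]furan-4-yl 3-methylbutanoate F6, and the SeO2/tBuOOH hydroxylation of step 14 then gives 21.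

Step 9 (allylindium addition to an enolised β-diketone). The enol form may be too poor an electrophile. The fallback reverses the order of oxidation and cyclisation; it sets out from 11 and comes back at 13. The non-enolised hydroxy enone 11 is cyclised with indium in THF/H2O to the bicyclic diol tert-butyl 2-[(1S,2R)-2-[(tert-butyldimethylsilyl)oxy]-4,8a-dihydroxy-7-methyl-1,2,3,4,4a,5,6,8a-octahydronaphthalen-1-yl]prop-2-enoate F7. Dess–Martin periodinane then oxidises its secondary alcohol only, leaving the tertiary one, to give 13.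

Step 14 (allylic hydroxylation). The reaction may stall or give alcohol/aldehyde mixtures. The fallback overshoots and corrects; it sets out from 19 and comes back at 20. Stoichiometric SeO2 in dioxane at 80 °C drives the oxidation to the enal (3aS,4R,6E,10E,11aR)-10-formyl-3-methylidene-2-oxo-6-{[(trifluoromethyl)sulfonyl]oxy}-2,3,3a,4,5,8,9,11a-octahydrocyclodeca[b]furan-4-yl 3-methylbutanoate F8. Luche reduction (NaBH4, CeCl3·7H2O, MeOH, −78 °C) touches only this aldehyde and gives 20.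

**Further compounds**
F1 | step 10 | tert-butyl 2-[(3'R,4'S)-3'-[(tert-butyldimethylsilyl)oxy]-4a'-hydroxy-6'-methyl-3',4',4a',7',8',8a'-hexahydro-2'H-spiro[oxirane-2,1'-naphthalen]-4'-yl]prop-2-enoate | CC1=CC2(O)C(CC1)C1(CO1)C[C@@H](O[Si](C)(C)C(C)(C)C)[C@@H]2C(=C)C(=O)OC(C)(C)C
F2 | step 10 | tert-butyl 2-[(1S,3Z,7E,10R)-10-[(tert-butyldimethylsilyl)oxy]-8-(hydroxymethyl)-4-methyl-2-oxocyclodeca-3,7-dien-1-yl]prop-2-enoate | C/C1=C/C(=O)[C@@H](C(=C)C(=O)OC(C)(C)C)[C@H](O[Si](C)(C)C(C)(C)C)C/C(CO)=C\CC1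
F3 | step 10 | tert-butyl 2-[(1R,2R,3Z,7E,10R)-10-[(tert-butyldimethylsilyl)oxy]-2-hydroxy-8-(hydroxymethyl)-4-methylcyclodeca-3,7-dien-1-yl]prop-2-enoate | C/C1=C/[C@@H](O)[C@@H](C(=C)C(=O)OC(C)(C)C)[C@H](O[Si](C)(C)C(C)(C)C)C/C(CO)=C\CC1
F4 | step 10 | (3aS,4R,6E,10Z,11aR)-4-hydroxy-6-(hydroxymethyl)-10-methyl-3-methylidene-3a,4,5,8,9,11a-hexahydrocyclodeca[b]furan-2(3H)-one | C=C1C(=O)O[C@@H]2/C=C(/C)CC/C=C(/CO)C[C@@H](O)[C@H]12
F5 | step 10 | (3aS,4R,6E,10Z,11aR)-4-hydroxy-10-methyl-3-methylidene-2-oxo-2,3,3a,4,5,8,9,11a-octahydrocyclodeca[b]furan-6-carbaldehyde | C=C1C(=O)O[C@@H]2/C=C(/C)CC/C=C(/C=O)C[C@@H](O)[C@H]12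
F6 | step 10 | (3aS,4R,6E,10Z,11aR)-6-formyl-10-methyl-3-methylidene-2-oxo-2,3,3a,4,5,8,9,11a-octahydrocyclodeca[b]furan-4-yl 3-methylbutanoate | C=C1C(=O)O[C@@H]2/C=C(/C)CC/C=C(/C=O)C[C@@H](OC(=O)CC(C)C)[C@H]12
F7 | step 9 | tert-butyl 2-[(1S,2R)-2-[(tert-butyldimethylsilyl)oxy]-4,8a-dihydroxy-7-methyl-1,2,3,4,4a,5,6,8a-octahydronaphthalen-1-yl]prop-2-enoate | CC1=CC2(O)C(CC1)C(O)C[C@@H](O[Si](C)(C)C(C)(C)C)[C@@H]2C(=C)C(=O)OC(C)(C)C
F8 | step 14 | (3aS,4R,6E,10E,11aR)-10-formyl-3-methylidene-2-oxo-6-{[(trifluoromethyl)sulfonyl]oxy}-2,3,3a,4,5,8,9,11a-octahydrocyclodeca[b]furan-4-yl 3-methylbutanoate | C=C1C(=O)O[C@@H]2/C=C(/C=O)CC/C=C(/OS(=O)(=O)C(F)(F)F)C[C@@H](OC(=O)CC(C)C)[C@H]12
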